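**Assumption:** the target has no stereocentre or stereoaxis, so it is achiral and needs no stereocontrol; rhamnetin (7-O-methylquercetin, CAS 90-19-7) is taken as a purchasable starting material.

**Retrosynthetic overview**
- Target ⇒ hydrogenolysis of three benzyl ethers (3, 3', 4') from the 8-acetate; the acetate is installed before the phenols are freed.
- 8-OAc ⇒ selective acetylation of the free 8-OH of a 5,8-quinol, whose 5-OH is chelated to the C-4 carbonyl.
- 8-OH ⇒ Elbs persulfate para-hydroxylation of the 5-hydroxyflavone (new C–O bond at C-8).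
- Tribenzyl ether ⇒ rhamnetin + benzyl bromide.
- No ring is formed: the A/C/B flavonol skeleton is bought intact in rhamnetin.

**Step 1**
Reactants: 1 rhamnetin (3,5,3',4'-tetrahydroxy-7-methoxyflavone); 2 benzyl bromide
Product: 3 3,3',4'-tris(benzyloxy)-5-hydroxy-7-methoxyflavone
Conditions: BnBr (3.3 eq), K2CO3 (3.5 eq), DMF, rt→40 °C, 16 h
Reagents that add atoms: benzyl bromide, BrCc1ccccc1
Why: Williamson etherification; the 5-OH is hydrogen-bonded to the C-4 carbonyl and is the least acidic and least nucleophilic hydroxyl, so limited BnBr with mild base stops at the 3,3',4'-triether (no stereocentre).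

**Step 2**
Reactants: 3 3,3',4'-tris(benzyloxy)-5-hydroxy-7-methoxyflavone; 4 potassium peroxodisulfate
Product: 6 3,3',4'-tris(benzyloxy)-5,8-dihydroxy-7-methoxyflavone, via potassium flavon-8-yl sulfate 5 (not isolated)
Conditions: K2S2O8 (1.5 eq), aq KOH, pyridine, 0 °C→rt, 24 h; recover unreacted 3; then aq HCl, Na2SO3 (cat.), 85 °C, 30 min, N2
Reagents that add atoms: potassium peroxodisulfate, [K+].[K+].[O-]S(=O)(=O)OOS([O-])(=O)=O
Why: Elbs persulfate oxidation; the 5-phenoxide attacks the peroxide oxygen through its only free para carbon (C-8) to give the aryl sulfate, which acid hydrolyses to the quinol, while benzyl ethers are inert to both stages.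

**Step 3**
Reactants: 6 3,3',4'-tris(benzyloxy)-5,8-dihydroxy-7-methoxyflavone; 7 acetic anhydride
Product: 8 8-acetoxy-3,3',4'-tris(benzyloxy)-5-hydroxy-7-methoxyflavone
Conditions: Ac2O (1.05 eq), pyridine, 0 °C, 2 h, Ar
Reagents that add atoms: acetic anhydride, CC(=O)OC(C)=O
Why: chemoselective O-acylation; the 8-OH is an ordinary phenol while the 5-OH is deactivated by chelation to the carbonyl, so one equivalent of anhydride at 0 °C should acetylate O-8 only.

**Step 4**
Reactants: 8 8-acetoxy-3,3',4'-tris(benzyloxy)-5-hydroxy-7-methoxyflavone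
Product: 9 gossypetin 7-methyl ether 8-acetate (8-acetoxy-3,5,3',4'-tetrahydroxy-7-methoxyflavone)
Conditions: H2 (1 atm), 10% Pd/C, EtOAc/THF 1:1, rt, 4 h
Reagents that add atoms: none
Why: catalytic hydrogenolysis of benzyl ethers under neutral, alcohol-free conditions leaves the aryl acetate and the chromone C2=C3 bond intact, and the 8-OAc has no neighbouring free OH (flanked by 7-OMe and O-1), so it cannot migrate; the product is achiral.

**Compound list**
1 | rhamnetin (3,5,3',4'-tetrahydroxy-7-methoxyflavone) | COc1cc(O)c2c(=O)c(O)c(-c3ccc(O)c(O)c3)oc2c1 | starting material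
2 | benzyl bromide | BrCc1ccccc1 | starting material
3 | 3,3',4'-tris(benzyloxy)-5-hydroxy-7-methoxyflavone | COc1cc(O)c2c(=O)c(OCc3ccccc3)c(-c3ccc(OCc4ccccc4)c(OCc4ccccc4)c3)oc2c1 | intermediate
4 | potassium peroxodisulfate | [K+].[K+].[O-]S(=O)(=O)OOS([O-])(=O)=O | starting material
5 | potassium 3,3',4'-tris(benzyloxy)-5-hydroxy-7-methoxyflavon-8-yl sulfate | COc1cc(O)c2c(=O)c(OCc3ccccc3)c(-c3ccc(OCc4ccccc4)c(OCc4ccccc4)c3)oc2c1OS(=O)(=O)[O-].[K+] | intermediate
6 | 3,3',4'-tris(benzyloxy)-5,8-dihydroxy-7-methoxyflavone | COc1cc(O)c2c(=O)c(OCc3ccccc3)c(-c3ccc(OCc4ccccc4)c(OCc4ccccc4)c3)oc2c1O | intermediate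
7 | acetic anhydride | CC(=O)OC(C)=O | starting material
8 | 8-acetoxy-3,3',4'-tris(benzyloxy)-5-hydroxy-7-methoxyflavone | COc1cc(O)c2c(=O)c(OCc3ccccc3)c(-c3ccc(OCc4ccccc4)c(OCc4ccccc4)c3)oc2c1OC(C)=O | intermediate
9 | gossypetin 7-methyl ether 8-acetate | COc1cc(O)c2c(=O)c(O)c(-c3ccc(O)c(O)c3)oc2c1OC(C)=O | target

**Total step count:** 4. **Longest linear sequence:** 4 (from rhamnetin).

**Three steps most likely to fail, with fallbacks**

Step 2 (Elbs oxidation: typically low conversion, poor solubility of the phenoxide, over-oxidation). The fallback sets out from 3 and comes back at 6. Instead of persulfate para-sulfation, oxidise the 5-phenol to the para-quinone by a Teuber oxidation (Fremy's salt, KH2PO4 buffer, acetone/H2O, rt), giving 3,3',4'-tris(benzyloxy)-7-methoxyflavone-5,8-quinone F1. Reduce the quinone with aqueous Na2S2O4 (EtOAc/H2O, rt) to the quinol 6 and continue with step 3. The chelated phenol may react slowly with Fremy's salt, so this is untested on this substrate.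

Step 3 (selectivity between 8-OH and 5-OH, and air sensitivity of the quinol in pyridine). The fallback sets out from 5 and comes back at 9. The Elbs sulfate is used as a protecting group for O-8 rather than being hydrolysed. After removal of unreacted 3, take up salt 5 (n-BuOH extraction or Bu4N+ ion pair) and benzylate its only free phenol, the 5-OH (BnBr, K2CO3, DMF, 70 °C), to potassium 3,5,3',4'-tetrakis(benzyloxy)-7-methoxyflavon-8-yl sulfate F2. Mild acid solvolysis of the sulfate (cat. TsOH, wet dioxane, 40–50 °C) gives 3,5,3',4'-tetrakis(benzyloxy)-8-hydroxy-7-methoxyflavone F3, in which O-8 is the only free hydroxyl. Acetylation without any selectivity demand (Ac2O, pyridine, DMAP) gives 8-acetoxy-3,5,3',4'-tetrakis(benzyloxy)-7-methoxyflavone F4. Hydrogenolysis as in step 4 (H2, Pd/C, EtOAc/THF) removes all four benzyl groups and delivers 9.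

Step 1 (mixtures of di-, tri- and tetra-benzyl ethers). The fallback sets out from 1 and comes back at 3. Benzylate exhaustively (BnBr 6 eq, K2CO3, DMF, 80 °C) to the single product 3,5,3',4'-tetrakis(benzyloxy)-7-methoxyflavone F5. Then remove only the 5-O-benzyl group, peri to the carbonyl, by chelation-controlled Lewis-acid cleavage (BCl3 1.1 eq, CH2Cl2, −78 °C, aqueous work-up), which gives 3.

**Further compounds**
F1 | step 2 | 3,3',4'-tris(benzyloxy)-7-methoxyflavone-5,8-quinone | COC1=CC(=O)C2=C(OC(-c3ccc(OCc4ccccc4)c(OCc4ccccc4)c3)=C(OCc3ccccc3)C2=O)C1=O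
F2 | step 3 | potassium 3,5,3',4'-tetrakis(benzyloxy)-7-methoxyflavon-8-yl sulfate | COc1cc(OCc2ccccc2)c2c(=O)c(OCc3ccccc3)c(-c3ccc(OCc4ccccc4)c(OCc4ccccc4)c3)oc2c1OS(=O)(=O)[O-].[K+]
F3 | step 3 | 3,5,3',4'-tetrakis(benzyloxy)-8-hydroxy-7-methoxyflavone | COc1cc(OCc2ccccc2)c2c(=O)c(OCc3ccccc3)c(-c3ccc(OCc4ccccc4)c(OCc4ccccc4)c3)oc2c1O
F4 | step 3 | 8-acetoxy-3,5,3',4'-tetrakis(benzyloxy)-7-methoxyflavone | COc1cc(OCc2ccccc2)c2c(=O)c(OCc3ccccc3)c(-c3ccc(OCc4ccccc4)c(OCc4ccccc4)c3)oc2c1OC(C)=O
F5 | step 1 | 3,5,3',4'-tetrakis(benzyloxy)-7-methoxyflavone | COc1cc(OCc2ccccc2)c2c(=O)c(OCc3ccccc3)c(-c3ccc(OCc4ccccc4)c(OCc4ccccc4)c3)oc2c1
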